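| flask | starting complex | incoming ligand | leaving ligand | remark | time |
|---|---|---|---|---|---|
| south | 0.10 M | 0.046 M | 0.10 M | run made earlier |  |
| south-west | 0.10 M | 0.14 M | 0.10 M | run made earlier |  |
| north-west | 0.10 M | 0.36 M | 0.10 M | run made earlier |  |
| Monday's | 0.10 M | 0.0500 M | 0.100 M |  | 5.0 min |
| Thursday's | 0.10 M | 0.150 M | 0.100 M |  | 5.0 min |
| Tuesday's | 0.10 M | 0.400 M | 0.100 M |  | 5.0 min |

| run | time / min | complex with one exchanged / % | complex with two exchanged / % | starting complex / % |
|---|---|---|---|---|
| south | 0.333 | 29.4 | 4.9 | 6.9 |
| south | 0.833 | 27.8 | 5.5 | 2.5 |
| south | 1.50 | 25.7 | 5.5 | 1.4 |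
| south | 2.50 | 25.5 | 5.6 | 0.2 |
| south-west | 0.333 | 33.6 | 41.9 | 0.5 |
| south-west | 0.833 | 21.5 | 53.8 | 0 |
| south-west | 1.50 | 16.3 | 58.5 | 0 |
| south-west | 2.50 | 13.9 | 60.6 | 0 |
| north-west | 0.333 | 1.1 | 89.9 | 0.1 |
| north-west | 0.833 | 0 | 89.7 | 0 |
| north-west | 1.50 | 0.4 | 90.7 | 0.3 |
| north-west | 2.50 | 0 | 90.1 | 0.1 |

(each reading ± 0.3 percentage points)



- which of these holds the largest part of the starting complex at the end of Monday's (starting complex / complex with two exchanged / complex with one exchanged)
- which of these holds the largest part of the starting complex at the end of Thursday's (starting complex / complex with two exchanged / complex with one exchanged)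
- which of these holds the largest part of the starting complex at the end of Tuesday's (starting complex / complex with two exchanged / complex with one exchanged)
- final complex with one exchanged in Thursday's, as a percentage of the starting complex charged

1. At 0.333 min the north-west run already reads 89.9% of complex with two exchanged, and at 2.50 min it reads 90.1%.
2. That flask holds 3.60 equivalents of incoming ligand, more than the two exchanges need. Yet part of the complex stands in no listed form.
3. Call that part the silent share: what the listed forms lack at the last reading. It reads 68.7% in the south run, 25.5% in the south-west run and 9.80% in the north-west run.
4. The loss number, a selectivity factor between silent loss and ligand attack, is the silent share times charged [incoming ligand]/[starting complex]. It reads 35.7% in the south-west run and 35.3% in the north-west run, but 31.6% in the south run.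
5. Thursday's, with 1.50 equivalents, lies between the south-west and north-west runs. The south-west loss number gives it a silent share of 23.8%, so the listed forms hold 76.2%.
6. Now the end state, taking Thursday's as finished by 5.0 min, twice the last reading time. The exchanges counted in the south-west listed forms fall short of the ligand charged by 4.90% of the starting complex charged. Scaled by silent share, this leaves Thursday's 145.4% in exchanges.
7. Complex with one exchanged is then 2 × listed − exchanges, which is 6.97%.

The forecast names complex with one exchanged for Monday's, complex with two exchanged for Thursday's and complex with two exchanged for Tuesday's. Its Thursday's figure of 9% stands above the one reckoned here. Its ground: “Ligand budget sets the outcome”.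

The flasks end led by complex with one exchanged on Monday's, complex with two exchanged on Thursday's and complex with two exchanged on Tuesday's. Thursday's holds 6.77% of complex with one exchanged, so the forecast stands.

    2 starting complex → homo dimer (k = 1.69 /M/s)
    complex with one exchanged + incoming ligand → leaving ligand + complex with two exchanged (k = 1.19 /M/s)
    starting complex + complex with one exchanged → side product (k = 0.588 /M/s)
    starting complex + incoming ligand → leaving ligand + complex with one exchanged (k = 6.33 /M/s)

Side product and homo dimer hold 23.5% in Thursday's, against the silent share of 23.8%. The neighbouring flask is Thursday's with 0.040 M of starting complex, which makes 3.75 equiv of incoming ligand. The loss number 35.7% gives it a silent share of 9.52%. Side product and homo dimer hold 9.25% there. That flask ends with 0% of complex with one exchanged and 90.8% of complex with two exchanged.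

Readings and results stem from a simulated flask for an exercise; scatter was added.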